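**Fraction left.** Count the substrate by the fraction left, x, and put the clock aside. Each flask holds substrate in the first phase and reagent in the second, and I want the target at the end.

| setting | gamma | eta | Sunday's | Wednesday's | Thursday's |
|---|---|---|---|---|---|
| substrate | 0.84 M | 0.84 M | 0.84 M | 0.84 M | 0.84 M |
| reagent in the second phase | 0.30 M | 2.4 M | 0.400 M | 1.20 M | 3.00 M |
| remark | run made earlier | run made earlier |  |  |  |
| time |  |  | 2.5 min | 2.5 min | 2.5 min |
| volume of the second phase over the first |  |  | 1.0 | 1.0 | 1.0 |

| run | time / min | target / % |
|---|---|---|
| gamma | 0.200 | 0.8 |
| gamma | 0.333 | 4.1 |
| gamma | 0.500 | 6.7 |
| gamma | 0.833 | 10.0 |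
| gamma | 1.50 | 15.9 |
| gamma | 2.50 | 24.0 |
| eta | 0.200 | 10.8 |
| eta | 0.333 | 19.7 |
| eta | 0.500 | 32.8 |
| eta | 0.833 | 49.3 |
| eta | 1.50 | 53.2 |
| eta | 2.50 | 43.1 |

(standard deviation of a reading: 1 percentage point)

- amount of target at the end, in percent of the substrate charged for Sunday's, Wednesday's, Thursday's, in this order
- the course of these numbers from the first flask to the last (hardly changes / rises, then falls / falls, then rises / rises all the way / falls all the way)

- in the second phase: reagent in the second phase; everything else is in the first
- charges count per volume of the first phase; a concentration in a rate is the amount of a species over the volume of its own phase; every rate counts per litre of the first phase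
- the earlier runs hold the two phases in the same ratio of volumes as the flask asked about
- "hardly changes" means that all values lie within two and a half points (for a concentration: within two and a half percent of the largest)

**Main step.** Take substrate + reagent → target by itself. Every substrate lost is then a target, so P, the target as a fraction of the substrate charged, is 1 − x. Its top lies at x = 0, with the whole charge as target.

**Second step.** In the eta run, target stands lower at 2.50 min than at 1.50 min, 43.1 % against 53.2 %. I therefore add target + reagent → over-reacted product. I assume both steps are first order in the same reagent concentration, so dividing one rate by the other removes that concentration and time with it. What remains is a single number κ, the second rate constant over the first. The curve becomes P = (x^κ − x)/(1 − κ). It peaks where x = κP, at a height P* = κ^(κ/(1 − κ)).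

I take the eta run's highest reading, 53.2 %, as P*, with its scatter of 1 percentage point. Near this height, −ln κ/(1 − κ) is close to 1.50, so κ reads 0.421. This κ, the selectivity factor, puts the peak where 22.4 % of the substrate charged is left.

**Reagent supply.** The reagent must still cross from the second phase, and I read how far along the curve a flask gets by the end from the earlier runs. Under the same assumption, the curve itself stays as it is. The gamma run ends at 24.0 %, on the rising side, and the eta run ends at 43.1 %, past the peak. I therefore expect Sunday's flask a little above the gamma run, Wednesday's flask close to the peak, and Thursday's flask below the eta run. That is a rise and then a fall, and I commit to no closer row than this.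

**The forecast.** It gives 29 %, 51 % and 22 %, with the course rises, then falls. Its ground for the competition is “with target about 0.4 times as competitive”, and my κ reads 0.421.

**The result.** The flasks give 28.0 %, 53.0 % and 31.1 %, with the course rises, then falls. Thursday's flask stands 9.1 points above the forecast.

    reagent in the reaction phase ⇌ reagent in the second phase, rate k1*([reagent in the reaction phase] - [reagent in the second phase]/K1) per volume of the first phase (partition coefficient = 0.670, kL = 0.0120 s⁻¹)
    substrate + reagent in the reaction phase → target (k = 0.0420 L mol⁻¹ s⁻¹)
    reagent in the reaction phase + target → over-reacted product (k = 0.0170 L mol⁻¹ s⁻¹)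
    reagent in the reaction phase → decomposed reagent (k = 0.00470 s⁻¹)

**What ran.** In Wednesday's flask the main step was still running at 1.25 min with 50.5 % substrate present, and at 2.50 min 29 % was left. At that substrate the curve with κ reads 52.5 %, and Wednesday's flask holds 53.0 %. In Thursday's flask substrate had fallen to 15.2 % by 1.25 min, below the 22.4 % at which the curve peaks, and the second step went on consuming the 52.8 % of target. With 2.0 % substrate left in Thursday's flask at 2.50 min, the curve reads 29.8 %, and that flask holds 31.1 %.

Readings and results are simulated from invented constants; the scatter is artificial.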